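Readings and results were computed from invented constants; noise was put on by code.

You are asked how far left-handed product leads right-handed product at the end of four flasks that differ in their temperature history, and which flask leads most.

| flask | left-handed substrate | right-handed substrate | reagent | free catalyst | racemization catalyst | added ligand | temperature | remark | time |
|---|---|---|---|---|---|---|---|---|---|
| alpha | 0.034 M | 0.034 M | 0.10 M | 8.5 mM | 50 µM | 11 mM | 5 °C | run made earlier |  |
| epsilon | 0.075 M | 0.075 M | 0.10 M | 8.5 mM | 50 µM | 11 mM | 38 °C | run made earlier |  |
| zeta | 0.050 M | 0.050 M | 0.20 M | 8.5 mM | 50 µM | 11 mM | 5 °C | run made earlier |  |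
| alder | 0.050 M | 0.050 M | 0.100 M | 8.5 mM | 50 µM | 11 mM | −10 °C |  | 30 h |
| birch | 0.050 M | 0.050 M | 0.100 M | 8.5 mM | 50 µM | 11 mM | 50 °C |  | 30 h |
| ash | 0.050 M | 0.050 M | 0.100 M | 8.5 mM | 50 µM | 11 mM |  | at 50 °C until 6.0 h, from then on at −10 °C | 30 h |
| maple | 0.050 M | 0.050 M | 0.100 M | 8.5 mM | 50 µM | 11 mM | 20 °C |  | 30 h |

alpha run (percent of the left-handed substrate and right-handed substrate together charged)

| time / h | left-handed product / % | right-handed product / % |
|---|---|---|
| 0.667 | 11.4 | 1.6 |
| 1.33 | 17.7 | 3.9 |
| 4.00 | 33.8 | 9.4 |
| 10.0 | 45.7 | 16.4 |

epsilon run (percent of the left-handed substrate and right-handed substrate together charged)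

| time / min | left-handed product / % | right-handed product / % |
|---|---|---|
| 8.00 | 10.3 | 2.6 |
| 15.0 | 15.1 | 3.0 |
| 40.0 | 26.7 | 8.0 |
| 120 | 35.7 | 12.8 |

zeta run (percent of the left-handed substrate and right-handed substrate together charged)

| time / h | left-handed product / % | right-handed product / % |
|---|---|---|
| 0.667 | 18.6 | 3.9 |
| 1.33 | 28.0 | 7.2 |
| 4.00 | 44.7 | 14.8 |
| 10.0 | 50.2 | 25.4 |

(each reading ± 0.5 percentage points)

- free catalyst is single-handed; left-handed substrate and right-handed substrate are mirror images of each other, charged as a racemate, each of them at the stated concentration
- the numbers in the tables scatter with a standard deviation of 0.5 percentage points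
- an excess is the difference of the two amounts in percent of their sum
- an excess is below zero if the other one leads

- the best flask by excess of left-handed product over right-handed product; "all alike" if 1.5 percentage points covers them all (alder / birch / ash / maple / all alike)
- excess of left-handed product over right-handed product at the end, alder
- excess of left-handed product over right-handed product at the end, birch
- excess of left-handed product over right-handed product at the end, ash
- excess of left-handed product over right-handed product at the end, maple

Work in logarithms and count decades. If each substrate keeps its hand, a product percentage doubled is the part of its own substrate consumed. At the last epsilon reading, left-handed substrate then stands at 28.6% of its charge and right-handed substrate at 74.4%, so their logarithms stand, as a reading, in the ratio 4.23. This is the selectivity factor, the decades lost by left-handed substrate for each decade lost by right-handed substrate. The last alpha reading, at 5 °C, gives 6.17 as a reading, which is larger.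

Now run birch slowly, using the epsilon factor. In the first instants the two substrates stand equal, so the products form in the ratio of that factor, and the excess begins near 61.8%. In the middle, left-handed substrate sinks faster than right-handed substrate, while the reagent covers the two substrates together 1.00 times, so it is charged for both hands. Near the end, take left-handed substrate at one part in 100. Right-handed substrate then stands at 33.7%, and the excess has fallen to 19.8%, less than at the start. What is about to matter is the reagent still there, 17.4% of its charge in this reckoning, which can go on making right-handed product. Birch is warmer than epsilon and runs 15.0 times as long, so I expect it to pass that point and end below that excess.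

Alder is colder than alpha and runs 3.00 times as long. Taking the alpha factor and left-handed substrate at one part in 10, right-handed substrate stands at 68.9% and the excess is 48.6%, more than in the birch reckoning. Maple and ash spend time warmer than alder, so alder is my choice.

The forecast also names alder, with 56% for alder, 28% for birch, 28% for ash and 29% for maple. Its birch stands above my reckoning, and of the warm flasks it says: “That would cap conversion in birch and ash, leaving them similar”.

The flasks give 51.9% in alder, 9.56% in birch, 24.0% in ash and 30.1% in maple, so alder leads.

    free catalyst + added ligand ⇌ idle complex (K = 570 M⁻¹, k = 14.0 M⁻¹ h⁻¹, Ea = 64.0 kJ mol⁻¹, ΔH = −33.0 kJ mol⁻¹)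
    reagent + free catalyst + left-handed substrate → free catalyst + left-handed product (k = 980 M⁻² h⁻¹, Ea = 37.0 kJ mol⁻¹)
    left-handed substrate + racemization catalyst ⇌ right-handed substrate + racemization catalyst, rate k3*[racemization catalyst]*[left-handed substrate] forward; the back reaction follows from the equilibrium constant (k = 140 M⁻¹ h⁻¹, Ea = 69.0 kJ mol⁻¹)
    reagent + free catalyst + right-handed substrate → free catalyst + right-handed product (k = 190 M⁻² h⁻¹, Ea = 43.0 kJ mol⁻¹)
    reagent + free catalyst → spent catalyst (k = 0.0340 M⁻¹ h⁻¹, Ea = 84.0 kJ mol⁻¹)
    racemization catalyst ⇌ dormant form (K = 5200, k = 0.180 h⁻¹, Ea = 84.0 kJ mol⁻¹, ΔH = −14.0 kJ mol⁻¹)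
    (constants at 20 °C)

The forecast parts from the flask at birch, by 18 percentage points. Birch keeps 0.070% of its left-handed substrate, and the epsilon factor turns that into 18.0% of right-handed substrate and an excess of 9.86%, against 9.56% in the flask. The neighbour of ash, charged with 0.040 M of reagent, keeps 41% of its left-handed substrate and 1.5% of its reagent. The same factor gives 81.1% of right-handed substrate and an excess of 51.5%. That neighbour flask ends at 50.6%.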